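One point here means one percent of the substrate charged, and an open dimer counts by the substrate in it, so whatever the three read species failed to add up to I took as open dimer. The gamma flask is the one asked about; the zeta flask had half its charge.

| flask | substrate | remark | time |
|---|---|---|---|
| gamma | 20 mM | the very flask that is asked about, followed so far |  |
| zeta | 10 mM | run made earlier |  |
| flask | 20 mM |  | 1.0 h |

| run | time / min | substrate / % | ring / % | isomer of the product / % |
|---|---|---|---|---|
| gamma | 0.417 | 17.4 | 32.2 | 27.3 |
| gamma | 0.667 | 6.4 | 25.1 | 43.1 |
| gamma | 1.33 | 1.2 | 8.1 | 66.0 |
| gamma | 2.50 | 0 | 3.3 | 71.6 |
| gamma | 5.00 | 0 | 4.2 | 71.8 |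
| zeta | 12.0 | 0 | 5.3 | 80.2 |
| zeta | 25.0 | 0.4 | 4.5 | 79.8 |
| zeta | 40.0 | 0.3 | 1.7 | 81.3 |
| zeta | 50.0 | 0.6 | 3.9 | 81.6 |
| zeta | 60.0 | 0 | 2.0 | 81.9 |

(readings scatter by 1 percentage point)

- a species is counted by the substrate in it: one open dimer counts as two
- the reaction counts as stopped when no species that holds the substrate changes by six tenths of a point or more over the second half of the time

* which holds at 1.0 h: what has brought the reaction to rest, or that it has not come to rest (all of the substrate has reacted / it is still moving / forward and back rates have come level)
* how much of the substrate has reacted by 1.0 h
* how much ring there is at 1.0 h, in percent of the substrate charged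
* how much isomer of the product there is at 1.0 h, in percent of the substrate charged
* how much open dimer there is at 1.0 h, in percent of the substrate charged
* amount of ring if the flask were left three thousand times as long, in percent of the substrate charged

At 0.417 min the gamma flask read substrate 17.4%, ring 32.2% and isomer 27.3%, so 23.1% read as open dimer. By 1.33 min substrate read 1.2%, ring had fallen to 8.1%, isomer had climbed to 66.0%, and the missing share stood at 24.7%. At 2.50 min substrate read 0%, and from there to 5.00 min the gamma readings of ring and isomer moved by 0.9 percentage points and 0.2 points, against a scatter of 1 point. I read the gamma run as open dimer made while substrate lasted, with ring then passing on to isomer.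

In the zeta flask, ring plus isomer averaged 84.4%, more than the 76.0% of the last gamma reading. So I let substrate be lost by closure at k[substrate] and by pairing at m times [substrate] squared. Each bit of substrate then closes with chance k/(k+m[substrate]), time drops out, and integrating that chance from the charge down to nothing gives a closed share of ln(1+a)/a, with a taken at the charge.

A rational approximation to that logarithm turned the zeta share into a = 0.393: this is the split number, pairing loss over closure loss at the start, a selectivity factor of sorts. Since a scales with the charge in this scheme, I reckoned 0.785 for the gamma flask, a closed share of 73.8% and open dimer 26.2%.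

Late ring over isomer, from both runs, read 0.0454, so for the gamma flask at the hour I reckoned ring 3.21% and isomer 70.6%. I called it stopped by the end of the substrate, and I kept the ring unchanged for the long wait.

The forecast said forward and back rates have come level, from “a fast ring–isomer equilibrium”, with conversion 100%, ring 3.5%, isomer 71.8%, open dimer 24.7% and 3.7% ring at the long time, so we parted on the stop and on that long ring.

The flask gave: all of the substrate has reacted, conversion 100%, ring 3.03%, isomer 71.3%, open dimer 25.7%, and ring 3.03% at the long time.

    substrate → ring (k = 0.0583 s⁻¹)
    2 substrate → open dimer (k = 1.11 M⁻¹ s⁻¹)
    ring ⇌ isomer of the product (K = 23.5, k = 0.0402 s⁻¹)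

Over the second half of the hour the largest change in the gamma flask was 0 points, with substrate at 0%. My split number had given the gamma flask 26.2% open dimer against the 25.7% found. Scaled to the neighbour flask with 80 mM of substrate, a became 3.14, and the same logarithm gave 54.8% open dimer; that flask held 54.1%.

All runs stem from a simulated flask with constants of no real substance.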